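**Retrosynthetic overview**

- Peniophorin 13 is taken back to its bis(aryl methyl ether) 12, a 1-benzofuran-2,6-dione (O1, lactone carbonyl C2, C3-aryl, C3a, C4-aryl, C5-OH, C6=O, C7-phenyl, C7a).
- The strategy rests on this feature: C5–C6–C7 of the six-membered ring is an intact phenylpyruvate (ester carbon, ketone, benzylic carbon), and C2–C3=C3a(–C4)–C7a is an aryl(benzyl)maleate. Cutting C7–C7a and C4–C5 (two ester condensations) and O1–C2 (lactone) gives maleate 6 and methyl phenylpyruvate 8.
- Forward ring order: the carbocycle (C3a, C4, C5, C6, C7, C7a) closes first by Claisen then Dieckmann condensation; the lactone (O1, C2, C3, C3a, C7a) closes second, on acidification in the same step.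
- 6 comes from alkenyl triflate 4 and boronic acid 5 (Suzuki–Miyaura); 4 comes from oxalylation of ester 1 with di-tert-butyl oxalate 2; 8 comes from phenylpyruvic acid 7.

Key step: step 5

Remark on the chemistry: the C2 ester of the maleate is carried as a tert-butyl ester, so that only the C7a methyl ester can acylate C7. The lactone is closed after acidification, because an enol lactone would not persist beside excess methoxide.

**Step 1**
Reactants: 1 methyl 3-(4-methoxyphenyl)propanoate; 2 di-tert-butyl oxalate
Product: 3 4-tert-butyl 1-methyl 2-(4-methoxybenzyl)-3-oxobutanedioate (racemic; largely enolised)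
Conditions: LiN(SiMe3)2 (2.1 equiv), THF, −78 °C; then 2, −78 to −20 °C; aq. HCl
Reagents that add atoms: none
Why: Crossed Claisen condensation, in which the lithium enolate of 1 should acylate on the non-enolisable, doubly activated oxalate 2, while the second equivalent of base stores the acidic product as its enolate so that neither reversal nor a second addition occurs.

**Step 2**
Reactants: 3 4-tert-butyl 1-methyl 2-(4-methoxybenzyl)-3-oxobutanedioate
Product: 4 4-tert-butyl 1-methyl (E)-2-(4-methoxybenzyl)-3-(trifluoromethanesulfonyloxy)but-2-enedioate (the two ester groups cis)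
Conditions: Tf2O, i-Pr2NEt, CH2Cl2, −78 to 0 °C
Reagents that add atoms: trifluoromethanesulfonic anhydride, O=S(=O)(OS(=O)(=O)C(F)(F)F)C(F)(F)F
Why: Enol triflate formation, in which the fully enolised keto diester is O-sulfonylated as its non-chelated ammonium enolate, which should place the triflate anti to the C1 methyl ester and so fix the two ester groups cis.

**Step 3**
Reactants: 4 4-tert-butyl 1-methyl (E)-2-(4-methoxybenzyl)-3-(trifluoromethanesulfonyloxy)but-2-enedioate; 5 4-methoxyphenylboronic acid
Product: 6 4-tert-butyl 1-methyl (Z)-2-(4-methoxybenzyl)-3-(4-methoxyphenyl)but-2-enedioate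
Conditions: Pd(PPh3)4 (5 mol %), K3PO4, 1,4-dioxane, 80 °C
Reagents that add atoms: none
Why: Suzuki–Miyaura coupling, in which the electron-poor alkenyl triflate should add oxidatively to zerovalent palladium and couple with retention of the double-bond geometry, so that the aryl group takes the place of the triflate and the maleate (Z) geometry follows.

**Step 4**
Reactants: 7 phenylpyruvic acid
Product: 8 methyl phenylpyruvate
Conditions: MeOH, H2SO4 (cat.), 50 °C
Reagents that add atoms: methanol, CO
Why: Fischer esterification of the carboxylic acid in methanol under acid catalysis, conditions under which the enolised 2-oxo group should not self-condense.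

**Step 5**
Reactants: 6 4-tert-butyl 1-methyl (Z)-2-(4-methoxybenzyl)-3-(4-methoxyphenyl)but-2-enedioate; 8 methyl phenylpyruvate
Product: 12 peniophorin bis(4-O-methyl) ether [5-hydroxy-3,4-bis(4-methoxyphenyl)-7-phenyl-1-benzofuran-2,6-dione], via open-chain Claisen adduct 9 (not isolated), via seco tert-butyl ester 10 (not isolated), via seco acid 11 (not isolated)
Conditions: 8 (1.3 equiv), NaOMe (3.5 equiv), THF, 0 °C; then 6, 0 to 65 °C; evaporate; TFA/CH2Cl2 (1:1), 23 °C; then PhMe, 80 °C (−H2O)
Reagents that add atoms: none
Why: Proposed new method: the preformed sodium enolate of 8 should be acylated at C7 by the C7a methyl ester of 6 (crossed Claisen) to give 9 as its C7a–C7–C6 diketonate, methoxide then removes a benzylic C4 hydrogen (vinylogous to the C2 ester) and this carbanion attacks the C5 methyl ester in a 6-exo-trig (enolendo) Dieckmann closure of the carbocycle, which settles as the doubly enolised dianion of 10. The lactone is closed only after acidification, since an enol lactone would be reopened by excess methoxide: TFA cleaves the tert-butyl ester to acid 11, whose carboxyl group is attacked by the cis C7a enol oxygen in a 5-exo-trig closure with loss of water. No stereocentre is formed and the oxidation level of 12 is reached without a redox reagent, because three acyl substitutions and two enolisations account for the whole change. The closest known reaction types are the alkoxide-driven Claisen–Dieckmann condensations of oxalates with bis(benzylic) ketones or diesters that give cyclic enolised polyketones, and the acid-induced closure of 2-hydroxyarylacetic acids to benzofuran-2(3H)-ones. The step needs cross- over self-condensation of 8, secured by adding 6 only after 8 is fully enolised so that no free ketone is present; C7a over C2 in the first acylation, secured by the tert-butyl ester at C2 (with two methyl esters, acylation at C2 followed by C4-to-C6 aldol closure and dehydration would end in a hexasubstituted phenol); and C5 over C6 in the ring closure, secured because C6 lies inside the diketonate and its attack would give only a reversible five-membered aldolate. The alkene geometry of 6 is not critical, since the C4 dienolate and the push-pull dianion of 10 can rotate about C3–C3a before the lactone is closed.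

**Step 6**
Reactants: 12 peniophorin bis(4-O-methyl) ether
Product: 13 peniophorin [5-hydroxy-3,4-bis(4-hydroxyphenyl)-7-phenyl-1-benzofuran-2,6-dione]
Conditions: BBr3 (6 equiv), CH2Cl2, −78 to 23 °C; then H2O
Reagents that add atoms: none
Why: Lewis acid cleavage of aryl methyl ethers by BBr3 (bromide attack on the methyl group of the boron-bound ether), which should leave the enol lactone and the hydroxyquinone methide, held as a borate until hydrolysis, untouched at low temperature.

**Compound list**

1 | methyl 3-(4-methoxyphenyl)propanoate | COC(=O)CCc1ccc(OC)cc1 | starting material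
2 | di-tert-butyl oxalate | CC(C)(C)OC(=O)C(=O)OC(C)(C)C | starting material
3 | 4-tert-butyl 1-methyl 2-(4-methoxybenzyl)-3-oxobutanedioate (racemic) | COC(=O)C(Cc1ccc(OC)cc1)C(=O)C(=O)OC(C)(C)C | intermediate
4 | 4-tert-butyl 1-methyl (E)-2-(4-methoxybenzyl)-3-(trifluoromethanesulfonyloxy)but-2-enedioate | COC(=O)/C(Cc1ccc(OC)cc1)=C(/OS(=O)(=O)C(F)(F)F)C(=O)OC(C)(C)C | intermediate
5 | 4-methoxyphenylboronic acid | COc1ccc(B(O)O)cc1 | starting material
6 | 4-tert-butyl 1-methyl (Z)-2-(4-methoxybenzyl)-3-(4-methoxyphenyl)but-2-enedioate | COC(=O)/C(Cc1ccc(OC)cc1)=C(/c1ccc(OC)cc1)C(=O)OC(C)(C)C | intermediate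
7 | phenylpyruvic acid (2-oxo-3-phenylpropanoic acid) | O=C(O)C(=O)Cc1ccccc1 | starting material
8 | methyl phenylpyruvate (methyl 2-oxo-3-phenylpropanoate) | COC(=O)C(=O)Cc1ccccc1 | intermediate
9 | 1-tert-butyl 7-methyl (Z)-3-(4-methoxybenzyl)-2-(4-methoxyphenyl)-4,6-dioxo-5-phenylhept-2-enedioate (C5 unassigned, enolised in the flask) | CC(C)(C)OC(=O)/C(c1ccc(OC)cc1)=C(/Cc1ccc(OC)cc1)C(=O)C(c1ccccc1)C(=O)C(=O)OC | intermediate
10 | tert-butyl (Z)-2-[2,5-dihydroxy-6-(4-methoxyphenyl)-4-oxo-3-phenylcyclohexa-2,5-dien-1-ylidene]-2-(4-methoxyphenyl)acetate (enol tautomer of the Dieckmann triketone) | CC(C)(C)OC(=O)/C(c1ccc(OC)cc1)=C1/C(c2ccc(OC)cc2)=C(O)C(=O)C(c2ccccc2)=C1O | intermediate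
11 | (Z)-2-[2,5-dihydroxy-6-(4-methoxyphenyl)-4-oxo-3-phenylcyclohexa-2,5-dien-1-ylidene]-2-(4-methoxyphenyl)acetic acid | OC(=O)/C(c1ccc(OC)cc1)=C1/C(c2ccc(OC)cc2)=C(O)C(=O)C(c2ccccc2)=C1O | intermediate
12 | peniophorin bis(4-O-methyl) ether, 5-hydroxy-3,4-bis(4-methoxyphenyl)-7-phenyl-1-benzofuran-2,6-dione | O=C1OC2=C(c3ccccc3)C(=O)C(O)=C(c3ccc(OC)cc3)C2=C1c1ccc(OC)cc1 | intermediate
13 | peniophorin, 5-hydroxy-3,4-bis(4-hydroxyphenyl)-7-phenyl-1-benzofuran-2,6-dione | O=C1OC2=C(c3ccccc3)C(=O)C(O)=C(c3ccc(O)cc3)C2=C1c1ccc(O)cc1 | target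

**Step count and risks**

Total step count: 6. Longest linear sequence: 5 steps (steps 1, 2, 3, 5, 6).

Steps most likely to fail:

1. Step 5 (the step marked as a new method). The first acylation may be too slow at the hindered, donor-conjugated C7a ester, so that self-condensation of the phenylpyruvate enolate or of the maleate dienolate overtakes it, or the sequence may stall at the open-chain adduct because the second deprotonation at C4 is not reached. Fallback by known chemistry, setting out from 5 and returning at 12:
   - Bromanil and NaOMe in MeOH would give 2,5-dibromo-3,6-dimethoxy-1,4-benzoquinone F1.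
   - Suzuki–Miyaura coupling of F1 with one equivalent of 5 (Pd(PPh3)4, K2CO3, dioxane) would give 2-bromo-3,6-dimethoxy-5-(4-methoxyphenyl)-1,4-benzoquinone F2.
   - A second coupling with phenylboronic acid would give 2,5-dimethoxy-3-(4-methoxyphenyl)-6-phenyl-1,4-benzoquinone F3.
   - Aqueous NaOH in MeOH, then acid, would give 2,5-dihydroxy-3-(4-methoxyphenyl)-6-phenyl-1,4-benzoquinone F4.
   - Heating F4 with 4-methoxyphenylacetic acid and NaOAc in Ac2O (O-acylation, then intramolecular Knoevenagel-type condensation on the neighbouring quinone carbonyl, a Perkin-type lactone annulation) would give 3,4-bis(4-methoxyphenyl)-2,6-dioxo-7-phenyl-2,6-dihydro-1-benzofuran-5-yl acetate F5.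
   - The two hydroxyl groups of F4 are interchanged by tautomerism, so the annulation is not regioselective; the isomer 3,7-bis(4-methoxyphenyl)-2,6-dioxo-4-phenyl-2,6-dihydro-1-benzofuran-5-yl acetate F6 would form alongside and would have to be removed by chromatography.
   - Hydrolysis of the enol acetate of F5 in warm aqueous AcOH/HCl would return the route at 12.

2. Step 2. The O-sulfonylation may proceed with poor geometric control, or the triflate may be cleaved back to 3 under the basic coupling conditions that follow. Fallback, setting out from 1 and 2 and returning at 6, without a triflate or palladium: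
   - 4-Methoxyphenylmagnesium bromide and 2 in THF at −78 °C would give tert-butyl 2-(4-methoxyphenyl)-2-oxoacetate F7.
   - Aldol addition of the lithium enolate of 1 (LiN(i-Pr)2, THF, −78 °C) to the non-enolisable ketone of F7 would give 1-tert-butyl 4-methyl 2-hydroxy-3-(4-methoxybenzyl)-2-(4-methoxyphenyl)butanedioate F8 as a diastereomer mixture.
   - Dehydration with SOCl2 and pyridine, which can only run toward the carbon between the two esters, would give 6 together with 4-tert-butyl 1-methyl (E)-2-(4-methoxybenzyl)-3-(4-methoxyphenyl)but-2-enedioate F9.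
   - F9 need not be removed, since both isomers enter the same dienolate under the base of step 5.

3. Step 6. The Lewis acid may open the enol lactone, or bromide may add to the quinone methide, before both ethers are cleaved. Fallback, setting out from 12 and returning at 13, in which the chromophore is taken out of play during ether cleavage:
   - Reduction of 12 with Na2S2O4 in aqueous THF would give racemic 5,6-dihydroxy-3,4-bis(4-methoxyphenyl)-7-phenyl-1-benzofuran-2(3H)-one F10.
   - BBr3 in CH2Cl2 on this plain aromatic lactone would give 5,6-dihydroxy-3,4-bis(4-hydroxyphenyl)-7-phenyl-1-benzofuran-2(3H)-one F11.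
   - Stirring F11 in air in buffered aqueous EtOAc would reoxidise the catechol and, after tautomerisation to the quinone methide, give 13.

**Further compounds**

F1 | step 5 | 2,5-dibromo-3,6-dimethoxycyclohexa-2,5-diene-1,4-dione | COC1=C(Br)C(=O)C(OC)=C(Br)C1=O
F2 | step 5 | 2-bromo-3,6-dimethoxy-5-(4-methoxyphenyl)cyclohexa-2,5-diene-1,4-dione | COC1=C(Br)C(=O)C(OC)=C(c2ccc(OC)cc2)C1=O
F3 | step 5 | 2,5-dimethoxy-3-(4-methoxyphenyl)-6-phenylcyclohexa-2,5-diene-1,4-dione | COC1=C(c2ccccc2)C(=O)C(OC)=C(c2ccc(OC)cc2)C1=O
F4 | step 5 | 2,5-dihydroxy-3-(4-methoxyphenyl)-6-phenylcyclohexa-2,5-diene-1,4-dione | OC1=C(c2ccccc2)C(=O)C(O)=C(c2ccc(OC)cc2)C1=O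
F5 | step 5 | 3,4-bis(4-methoxyphenyl)-2,6-dioxo-7-phenyl-2,6-dihydro-1-benzofuran-5-yl acetate | O=C1OC2=C(c3ccccc3)C(=O)C(OC(C)=O)=C(c3ccc(OC)cc3)C2=C1c1ccc(OC)cc1
F6 | step 5 | 3,7-bis(4-methoxyphenyl)-2,6-dioxo-4-phenyl-2,6-dihydro-1-benzofuran-5-yl acetate | O=C1OC2=C(c3ccc(OC)cc3)C(=O)C(OC(C)=O)=C(c3ccccc3)C2=C1c1ccc(OC)cc1
F7 | step 2 | tert-butyl 2-(4-methoxyphenyl)-2-oxoacetate | COc1ccc(C(=O)C(=O)OC(C)(C)C)cc1
F8 | step 2 | 1-tert-butyl 4-methyl 2-hydroxy-3-(4-methoxybenzyl)-2-(4-methoxyphenyl)butanedioate (diastereomer mixture) | COC(=O)C(Cc1ccc(OC)cc1)C(O)(c1ccc(OC)cc1)C(=O)OC(C)(C)C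
F9 | step 2 | 4-tert-butyl 1-methyl (E)-2-(4-methoxybenzyl)-3-(4-methoxyphenyl)but-2-enedioate | COC(=O)/C(Cc1ccc(OC)cc1)=C(\c1ccc(OC)cc1)C(=O)OC(C)(C)C
F10 | step 6 | 5,6-dihydroxy-3,4-bis(4-methoxyphenyl)-7-phenyl-1-benzofuran-2(3H)-one (racemic) | O=C1Oc2c(-c3ccccc3)c(O)c(O)c(-c3ccc(OC)cc3)c2C1c1ccc(OC)cc1
F11 | step 6 | 5,6-dihydroxy-3,4-bis(4-hydroxyphenyl)-7-phenyl-1-benzofuran-2(3H)-one (racemic) | O=C1Oc2c(-c3ccccc3)c(O)c(O)c(-c3ccc(O)cc3)c2C1c1ccc(O)cc1
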